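Readings and results come from a simulation from invented constants; the scatter is artificial.

The time set for the row, 40 h, was what I had to keep or change before charging the four flasks. I took it that Z and L give J and G, J turns into G over E, and L makes E from D.

| flask | Z | L | D | remark | time |
|---|---|---|---|---|---|
| larch | 0.20 M | 0.89 equiv | 4.1 mol% | run made earlier |  |
| maple | 0.20 M | 2.9 equiv | 4.1 mol% | run made earlier |  |
| Friday's | 0.20 M | 0.800 equiv | 4.1 mol% |  | 40 h |
| Tuesday's | 0.20 M | 1.00 equiv | 4.1 mol% |  | 40 h |
| Saturday's | 0.20 M | 1.50 equiv | 4.1 mol% |  | 40 h |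
| Monday's | 0.20 M | 2.50 equiv | 4.1 mol% |  | 40 h |

| run | time / h | J / % | Z / % |
|---|---|---|---|
| larch | 3.00 | 40 | 49 |
| larch | 6.00 | 37 | 37 |
| larch | 10.0 | 23 | 31 |
| larch | 12.0 | 20 | 31 |
| larch | 15.0 | 15 | 27 |
| larch | 20.0 | 9 | 27 |
| maple | 1.50 | 73 | 20 |
| maple | 2.50 | 68 | 10 |
| maple | 4.00 | 54 | 6 |
| maple | 8.00 | 26 | 7 |
| maple | 12.0 | 17 | 0 |
| maple | 20.0 | 6 | 0 |

(each reading ± 2 percentage points)

- the numbers in the tables scatter by 2 percentage points (one standard deviation)
- steps thought possible: Z + L <-> J; Z + L <-> G; J + E <-> G + E; L + D -> E + X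
- "hardly changes" means that all values lie within two and a half points (for a concentration: within two and a half percent of the largest)

- [J] at the end for Friday's, Tuesday's, Saturday's, Monday's, in this order
- the shape of the row from first to last (falls all the way / rises, then falls / hardly changes / falls, then rises / rises all the way)

In the larch and maple runs J falls after its early readings, so I replaced each falling curve by one mean rate, a pseudo-first-order fall with E taken as steady. From this I carried forward the survival share, the part of J above its floor that outlasts the stretch from the last reading to the end.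

In the maple run J fell from 54% at 4.00 h to 6% at 20.0 h, a mean rate of 0.137 h⁻¹, which gives a survival share of 0.0642. In the larch run J fell from 37% at 6.00 h to 9% at 20.0 h, a mean rate of 0.101 h⁻¹, and its share of 0.133 is twice the maple one.

The mean has an error. The maple fall ran at 0.183 h⁻¹ from 4.00 h to 8.00 h, and from 8.00 h to 20.0 h it ran at 0.122 h⁻¹, which is slower. The step from J to G also has a way back, so I allowed for a floor: J at the end is the floor plus the share of what stood above it at the last reading.

With the floor set at zero, the tail at the end is 0.385% of the Z charged at maple's share and 1.19% at larch's, against a scatter of 2 percentage points. So I left the time and the charges as they stood, expecting a floor plus a tail that is larger at low L.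

The forecast gave 0.011 M, 0.0119 M, 0.013 M and 0.0133 M, a row that rises all the way, with the words “J still rises across the row”.

The flasks gave 0.00563 M, 0.00665 M, 0.00516 M and 0.00436 M, a row that rises, then falls, turning at 1.1 equiv.

    Z + L ⇌ J (K = 29.0 M⁻¹, k = 2.50 M⁻¹ h⁻¹)
    Z + L ⇌ G (K = 1400 M⁻¹, k = 0.190 M⁻¹ h⁻¹)
    J + E ⇌ G + E, rate k3*[E]*[J] forward; the back reaction follows from the equilibrium constant (k = 21.0 M⁻¹ h⁻¹)
    L + D → E + X (k = 2.30 M⁻¹ h⁻¹)

In Friday's flask at 40.0 h, with each step taken net, J was made at 0.464 of the rate at which it was used up. Monday's J went from 6.02% at 20.0 h to 2.18% at 40.0 h, and maple's share turns this into a floor of 1.92%, against 2.02% standing at 400 h. Friday's J went from 9.98% to 2.82% over the same stretch, and larch's share gives 1.72%, against 1.52% standing at 400 h.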